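**Plan**
1. Retrosynthetic cuts, in order: the C6–O ester bond; C14=C15, C11–C12 and C9=C11 of the side chain; the C8–O and C6–O bonds of ring B; the C1 oxygen; C3–C4 of ring A; C10–C1 and C10–C20.
2. Enabling feature: in ring A the quaternary carbon C4 (bearing C18 and C19) is bonded directly to the ring-fusion stereocentre C5. C4/C18/C19 are therefore the isopropenyl group of (R)-carvone, whose ring is ring B (C=O = C9, ring methyl = C17 on C8, CH = C5). Adding H• to that alkene gives a tertiary C4 radical that can close onto C3 of an acryloyl group held on C10.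
3. Forward order: ring B is bought; C20 and C1–C3 are placed on C10; ring A closes through C3–C4; C1 is deoxygenated; C6 is oxidised; C9=O becomes C9=C11; hydroboration/Suzuki coupling joins C11–C12; C15 is added; the angelate goes on last.
4. Stereochemistry: C5 from carvone; C10 by aldol attack anti to the isopropenyl group; C6 by α-face oxidation of a dienol ether; C9 by α-face hydroboration; C8 by 6α-OH-directed epoxidation; C13 by Sharpless epoxidation with L-(+)-DET; the Z alkene from angelic acid.

Key step: step 4

Remark: labdane numbering is used throughout, also for the monocyclic precursors (ring A: C1–C5, C10; ring B: C5–C10; C17 on C8, C18/C19 on C4, C20 on C10, chain C11–C16). α is the face of H-5 and β the face of C20. A centre that is erased again later is left open in name and SMILES.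

**Step 1**
Reactants: 1 (R)-(−)-carvone; 2 iodomethane
Product: 4 6-methylcarvone (carvone C6 = C10; both epimers), via carvone lithium dienolate 3 (not isolated)
Conditions: LiN(iPr)2, THF, −78 °C; MeI, −78 → 0 °C
Reagents that add atoms: iodomethane 2, CI
Why: Kinetic α′-deprotonation of the enone followed by SN2 enolate alkylation puts C20 on the future C10, and the epimer mixture at this carbon is harmless because step 2 planarises it again.

**Step 2**
Reactants: 4 6-methylcarvone; 5 acrolein
Product: 7 6-(1-hydroxyallyl)-6-methylcarvone (hydroxyallyl trans to isopropenyl; both carbinol epimers), via tetrasubstituted lithium enolate 6 (not isolated)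
Conditions: LiN(iPr)2, THF, −78 → −20 °C; acrolein, −78 °C; AcOH quench at −78 °C
Reagents that add atoms: acrolein 5, C=CC=O
Why: In this aldol 1,2-addition the aldehyde approaches the enolate face opposite the neighbouring isopropenyl group, so C1 ends trans to C4 and C20 becomes β, which sets quaternary C10, while the cold acidic quench prevents retro-aldol reaction and the carbinol centre disappears in step 3.

**Step 3**
Reactants: 7 6-(1-hydroxyallyl)-6-methylcarvone
Product: 8 6-acryloyl-6-methylcarvone (acryloyl trans to isopropenyl, methyl cis)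
Conditions: Dess–Martin periodinane, CH2Cl2, 0 °C → rt
Reagents that add atoms: none
Why: Dess–Martin oxidation of the secondary allylic alcohol proceeds without base, so the retro-aldol-prone β-hydroxy ketone and the non-enolisable β-diketone product both survive.

**Step 4**
Reactants: 8 6-acryloyl-6-methylcarvone
Product: 9 11-nordrim-7-ene-1,9-dione (4,4,8,10-tetramethyl-trans-octal-7-ene-1,9-dione; 5α-H, 10β-CH3)
Conditions: Fe(acac)3 (30 mol %), PhSiH3, EtOH, 60 °C, high dilution
Reagents that add atoms: none
Why: PhSiH3 and EtOH turn Fe(acac)3 into a trivalent iron hydride, which hands a hydrogen atom to the terminal CH2 of the isopropenyl group, so that this carbon becomes the second methyl group on C4 and C4 a nucleophilic tertiary radical. The radical adds to C3, the β-carbon of the acryloyl group (intramolecular Giese addition), and the C2 α-keto radical is reduced by divalent iron to an enolate that EtOH protonates, which returns trivalent iron to the cycle. The closest known reaction type is the iron-catalysed reductive olefin–enone coupling by metal-hydride hydrogen atom transfer, used here intramolecularly. Ring A closes in the 6-endo-trig mode of a 4-oxohex-5-enyl radical, whereas 5-exo attack at C2 would pair the nucleophilic radical with the electron-rich end of the enone and leave an unstabilised primary radical. No stereocentre is formed (C4 carries two methyl groups, C2 and C3 are CH2), and the trans ring fusion follows from the trans arrangement of the two arms on C5 (from carvone) and C10 (step 2). The step needs hydrogen atom transfer to the electron-neutral 1,1-disubstituted alkene in preference to the two electron-poor alkenes, which the polarity-sensitive iron hydride and the stability of the tertiary radical secure, while the ring enone is out of reach of C4 (a four-membered ring would result) and high dilution disfavours intermolecular addition.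

**Step 5**
Reactants: 9 11-nordrim-7-ene-1,9-dione
Product: 10 1-hydroxy-11-nordrim-7-en-9-one (C1 epimers, mainly the equatorial 1β-alcohol expected)
Conditions: NaBH4, MeOH–CH2Cl2, −78 → −40 °C
Reagents that add atoms: none
Why: In this chemoselective borohydride 1,2-reduction the saturated C1 ketone is more electrophilic than the cross-conjugated, α-methylated C9 enone, the low temperature suppresses retro-aldol and retro-Claisen cleavage, and the new C1 centre is erased in step 7.

**Step 6**
Reactants: 10 1-hydroxy-11-nordrim-7-en-9-one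
Product: 11 1-O-(imidazol-1-ylthiocarbonyl) derivative of 10
Conditions: 1,1′-thiocarbonyldiimidazole, DMAP (cat.), ClCH2CH2Cl, reflux
Reagents that add atoms: 1,1′-thiocarbonyldiimidazole, S=C(n1ccnc1)n1ccnc1
Why: Thioacylation under nearly neutral conditions (first half of a Barton–McCombie deoxygenation) avoids the free C1 alkoxide of a xanthate protocol, which could fragment by retro-aldol reaction.

**Step 7**
Reactants: 11 1-O-(imidazol-1-ylthiocarbonyl) derivative
Product: 12 11-nordrim-7-en-9-one (5α-H, 10β-CH3)
Conditions: Bu3SnH, AIBN (cat.), toluene, 100 °C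
Reagents that add atoms: none
Why: In the Barton–McCombie radical deoxygenation the stannyl radical adds to C=S, the secondary C1 radical is released and is quenched by Bu3SnH, and the hindered trisubstituted enone is not touched.

**Step 8**
Reactants: 12 11-nordrim-7-en-9-one
Product: 13 9-(tert-butyldimethylsilyloxy)-11-nordrima-6,8-diene
Conditions: TBSOTf, Et3N, CH2Cl2, 0 °C → rt
Reagents that add atoms: tert-butyldimethylsilyl triflate, CC(C)(C)[Si](C)(C)OS(=O)(=O)C(F)(F)F
Why: Soft enolisation (O-silylation, then loss of a γ-proton) can only take place at C6 because C10 is quaternary, so the linear silyl dienol ether is the sole possible product.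

**Step 9**
Reactants: 13 9-(tert-butyldimethylsilyloxy)-11-nordrima-6,8-diene
Product: 15 6α-hydroxy-11-nordrim-7-en-9-one, via vinylogous silyloxy epoxide 14 (not isolated)
Conditions: dimethyldioxirane, acetone–CH2Cl2, −40 °C; then PPTS (cat.), THF–H2O, rt
Reagents that add atoms: dimethyldioxirane, CC1(C)OO1
Why: In this vinylogous Rubottom oxidation the oxidant should attack the open distal C6=C7 bond rather than the tetrasubstituted C8=C9 bond buried between C10 and the silyl group, from the α face because the β face of C6 lies under the axial methyl groups C19 and C20, and acid-catalysed opening of the epoxide with loss of silanol restores the enone with an equatorial 6α-OH.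

**Step 10**
Reactants: 15 6α-hydroxy-11-nordrim-7-en-9-one
Product: 16 6α-(tert-butyldimethylsilyloxy)-11-nordrim-7-en-9-one
Conditions: TBSOTf, 2,6-lutidine, CH2Cl2, −78 → 0 °C
Reagents that add atoms: tert-butyldimethylsilyl triflate, CC(C)(C)[Si](C)(C)OS(=O)(=O)C(F)(F)F
Why: Silyl ether formation with the reactive triflate copes with the hindered alcohol and masks it against the organotitanium and borane reagents that follow, without touching C6.

**Step 11**
Reactants: 16 6α-(tert-butyldimethylsilyloxy)-11-nordrim-7-en-9-one
Product: 17 6α-(tert-butyldimethylsilyloxy)drima-7,9(11)-diene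
Conditions: Cp2TiMe2, toluene, 75 °C, dark
Reagents that add atoms: dimethyltitanocene Cp2TiMe2, C[Ti+2]C.[cH-]1cccc1.[cH-]1cccc1
Why: In the Petasis methylenation the thermally formed Cp2Ti=CH2 adds to C9=O by [2+2] cycloaddition/cycloreversion, a non-basic process that tolerates carbonyl groups next to quaternary carbons and cannot deprotonate the vinylogously acidic C6–H, so C6 keeps its configuration.

**Step 12**
Reactants: 18 propargyl alcohol
Product: 20 (E)-3-iodo-2-methylprop-2-en-1-ol, via alkenylalane 19 (not isolated)
Conditions: AlMe3, Cp2ZrCl2 (cat.), CH2Cl2, 0 °C → rt; I2, THF, −30 °C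
Reagents that add atoms: trimethylaluminium, C[Al](C)C; iodine, [I][I]
Why: Negishi zirconium-catalysed carboalumination adds methyl and aluminium syn across the alkyne with aluminium at the terminal carbon, and iodinolysis with retention gives the E iodide.

**Step 13**
Reactants: 17 6α-(tert-butyldimethylsilyloxy)drima-7,9(11)-diene; 20 (E)-3-iodo-2-methylprop-2-en-1-ol
Product: 22 (12E)-6α-(tert-butyldimethylsilyloxy)-15-norlabda-7,12-dien-14-ol, via B-alkyl-9-BBN adduct 21 (not isolated)
Conditions: 9-BBN, THF, rt → 50 °C; then 20, Pd(dppf)Cl2 (cat.), AsPh3 (cat.), Cs2CO3, DMF–H2O, rt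
Reagents that add atoms: (E)-3-iodo-2-methylprop-2-en-1-ol 20, OC/C(C)=C/I
Why: Hydroboration of the 1,1-disubstituted C9=C11 bond (the trisubstituted C7=C8 bond is inert to 9-BBN) places boron on C11 and delivers hydrogen to C9 from the α face, opposite the axial C20 on the neighbouring carbon, which sets C9 (9α-H, 9β-chain), and the B-alkyl Suzuki–Miyaura coupling on zerovalent palladium then joins C11 to C12 with retention of the E geometry.

**Step 14**
Reactants: 22 (12E)-6α-(tert-butyldimethylsilyloxy)-15-norlabda-7,12-dien-14-ol
Product: 23 (12E)-15-norlabda-7,12-diene-6α,14-diol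
Conditions: Bu4NF, THF, rt → 45 °C
Reagents that add atoms: none
Why: Fluoride-induced desilylation frees the 6α-OH that has to direct the epoxidation of step 16, and nothing else in the molecule responds to fluoride.

**Step 15**
Reactants: 23 (12E)-15-norlabda-7,12-diene-6α,14-diol
Product: 24 (12S,13S)-12,13-epoxy-15-norlabd-7-ene-6α,14-diol
Conditions: Ti(OiPr)4, L-(+)-diethyl tartrate, t-BuOOH, 4 Å MS, CH2Cl2, −20 °C
Reagents that add atoms: tert-butyl hydroperoxide, CC(C)(C)OO
Why: In the Sharpless asymmetric epoxidation the Ti(OiPr)4/L-(+)-tartrate catalyst, which turns (E)-2-methylalk-2-en-1-ols into (2S,3S)-epoxy alcohols, sets C13 by reagent control (13S here, 13R after step 17 because the priorities change), while the hindered cyclic allylic alcohol reacts far more slowly and could only give the syn epoxide wanted in step 16.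

**Step 16**
Reactants: 24 (12S,13S)-12,13-epoxy-15-norlabd-7-ene-6α,14-diol
Product: 25 (12S,13S)-7α,8α:12,13-diepoxy-15-norlabdane-6α,14-diol
Conditions: mCPBA, CH2Cl2, 0 °C
Reagents that add atoms: 3-chloroperbenzoic acid, OOC(=O)c1cccc(Cl)c1
Why: In this hydroxyl-directed peracid epoxidation (Henbest effect) hydrogen bonding to the pseudo-equatorial 6α-OH and the shielding of the β face by C20 both guide the peracid to the α face of the only remaining alkene, which sets the C8–O bond α and leaves C17 β.

**Step 17**
Reactants: 25 (12S,13S)-7α,8α:12,13-diepoxy-15-norlabdane-6α,14-diol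
Product: 26 (13R)-15-norlabdane-6α,8α,13,14-tetraol
Conditions: LiAlH4, THF, 0 °C → reflux
Reagents that add atoms: none
Why: SN2 hydride opening of both trisubstituted epoxides at their secondary carbons (C12 in the chain, C7 in ring B) leaves the tertiary C13–O and C8–O bonds and both configurations untouched, and the more accessible chain epoxide reacts first, so that no C8 alkoxide meets an intact epoxide.

**Step 18**
Reactants: 26 (13R)-15-norlabdane-6α,8α,13,14-tetraol
Product: 27 14-O-tosyl derivative of 26
Conditions: TsCl, Et3N, Bu2SnO (cat.), CH2Cl2, rt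
Reagents that add atoms: 4-toluenesulfonyl chloride, Cc1ccc(cc1)S(=O)(=O)Cl
Why: Stannylene-acetal-catalysed monosulfonylation activates only the 13,14-glycol and tosylates its primary oxygen, so the hindered secondary 6α-OH and the tertiary alcohols stay free.

**Step 19**
Reactants: 27 14-O-tosyl derivative of 26
Product: 29 (13R)-labd-14-ene-6α,8α,13-triol (6α-hydroxysclareol), via terminal 13,14-epoxide 28 (not isolated)
Conditions: Me3SI, n-BuLi (excess), THF, −10 °C → rt
Reagents that add atoms: trimethylsulfonium iodide, C[S+](C)C.[I-]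
Why: Base closes the hydroxy tosylate to the 13,14-epoxide without breaking the C13–O bond, dimethylsulfonium methylide opens it at the CH2 terminus, and the betaine loses Me2S by ylide-mediated elimination (one-carbon homologation of a terminal epoxide to an allylic alcohol), which adds C15 and leaves C13 unchanged.

**Step 20**
Reactants: 29 (13R)-labd-14-ene-6α,8α,13-triol; 30 angelic acid
Product: 32 (13R)-6α-angeloyloxylabd-14-ene-8α,13-diol (target), via mixed anhydride 31 (not isolated)
Conditions: 30, 2,4,6-Cl3C6H2COCl, Et3N, toluene, rt; then 29, 80 °C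
Reagents that add atoms: angelic acid 30, C/C=C(/C)C(=O)O
Why: Yamaguchi-type mixed-anhydride esterification run without a nucleophilic catalyst avoids the addition–elimination path that turns angelates into tiglates, and only the secondary 6α-OH is acylated because both other alcohols are tertiary.

**Compound list**
1 | (R)-(−)-carvone | CC1=CC[C@H](CC1=O)C(=C)C | starting material
2 | iodomethane | CI | starting material
3 | carvone lithium dienolate | [Li+].[O-]C1=C[C@H](C(C)=C)CC=C1C | intermediate
4 | 6-methylcarvone, (5R)-2,6-dimethyl-5-(prop-1-en-2-yl)cyclohex-2-en-1-one, both C6 (= C10) epimers | O=C1C(C)[C@H](C(C)=C)CC=C1C | intermediate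
5 | acrolein | C=CC=O | starting material
6 | tetrasubstituted lithium enolate of 4 | [Li+].[O-]C1=C(C)[C@H](C(C)=C)CC=C1C | intermediate
7 | 6-(1-hydroxyallyl)-6-methylcarvone, hydroxyallyl trans to isopropenyl, carbinol epimers | O=C1[C@@](C)(C(O)C=C)[C@H](C(C)=C)CC=C1C | intermediate
8 | 6-acryloyl-6-methylcarvone, acryloyl trans to isopropenyl | O=C1[C@@](C)(C(=O)C=C)[C@H](C(C)=C)CC=C1C | intermediate
9 | 11-nordrim-7-ene-1,9-dione (5α-H, 10β-CH3) | O=C1[C@@]2(C)C(=O)CCC(C)(C)[C@@H]2CC=C1C | intermediate
10 | 1-hydroxy-11-nordrim-7-en-9-one, C1 epimers | O=C1[C@@]2(C)C(O)CCC(C)(C)[C@@H]2CC=C1C | intermediate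
11 | 1-O-(imidazol-1-ylthiocarbonyl)-1-hydroxy-11-nordrim-7-en-9-one | O=C1[C@@]2(C)C(OC(=S)n3ccnc3)CCC(C)(C)[C@@H]2CC=C1C | intermediate
12 | 11-nordrim-7-en-9-one | O=C1[C@@]2(C)CCCC(C)(C)[C@@H]2CC=C1C | intermediate
13 | 9-(tert-butyldimethylsilyloxy)-11-nordrima-6,8-diene | CC1=C(O[Si](C)(C)C(C)(C)C)[C@@]2(C)CCCC(C)(C)[C@@H]2C=C1 | intermediate
14 | 6α,7α-epoxy-9-(tert-butyldimethylsilyloxy)-11-nordrim-8-ene | CC1=C(O[Si](C)(C)C(C)(C)C)[C@@]2(C)CCCC(C)(C)[C@@H]2[C@H]3O[C@H]31 | intermediate
15 | 6α-hydroxy-11-nordrim-7-en-9-one | O=C1[C@@]2(C)CCCC(C)(C)[C@@H]2[C@@H](O)C=C1C | intermediate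
16 | 6α-(tert-butyldimethylsilyloxy)-11-nordrim-7-en-9-one | O=C1[C@@]2(C)CCCC(C)(C)[C@@H]2[C@@H](O[Si](C)(C)C(C)(C)C)C=C1C | intermediate
17 | 6α-(tert-butyldimethylsilyloxy)drima-7,9(11)-diene | C=C1[C@@]2(C)CCCC(C)(C)[C@@H]2[C@@H](O[Si](C)(C)C(C)(C)C)C=C1C | intermediate
18 | propargyl alcohol | C#CCO | starting material
19 | (E)-alkenylalane from carboalumination of 18 (O- and C-bound AlMe2) | C[Al](C)OC/C(C)=C/[Al](C)C | intermediate
20 | (E)-3-iodo-2-methylprop-2-en-1-ol | OC/C(C)=C/I | intermediate
21 | 11-(9-borabicyclo[3.3.1]non-9-yl)-6α-(tert-butyldimethylsilyloxy)drim-7-ene (9α-H) | C3CC4CCCC(C3)B4C[C@@H]1[C@@]2(C)CCCC(C)(C)[C@@H]2[C@@H](O[Si](C)(C)C(C)(C)C)C=C1C | intermediate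
22 | (12E)-6α-(tert-butyldimethylsilyloxy)-15-norlabda-7,12-dien-14-ol | OC/C(C)=C/C[C@@H]1[C@@]2(C)CCCC(C)(C)[C@@H]2[C@@H](O[Si](C)(C)C(C)(C)C)C=C1C | intermediate
23 | (12E)-15-norlabda-7,12-diene-6α,14-diol | OC/C(C)=C/C[C@@H]1[C@@]2(C)CCCC(C)(C)[C@@H]2[C@@H](O)C=C1C | intermediate
24 | (12S,13S)-12,13-epoxy-15-norlabd-7-ene-6α,14-diol | OC[C@]3(C)O[C@H]3C[C@@H]1[C@@]2(C)CCCC(C)(C)[C@@H]2[C@@H](O)C=C1C | intermediate
25 | (12S,13S)-7α,8α:12,13-diepoxy-15-norlabdane-6α,14-diol | OC[C@]3(C)O[C@H]3C[C@@H]1[C@@]2(C)CCCC(C)(C)[C@@H]2[C@@H](O)[C@H]4O[C@@]14C | intermediate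
26 | (13R)-15-norlabdane-6α,8α,13,14-tetraol | OC[C@](C)(O)CC[C@@H]1[C@@]2(C)CCCC(C)(C)[C@@H]2[C@@H](O)C[C@@]1(C)O | intermediate
27 | (13R)-14-tosyloxy-15-norlabdane-6α,8α,13-triol | Cc1ccc(cc1)S(=O)(=O)OC[C@](C)(O)CC[C@@H]1[C@@]2(C)CCCC(C)(C)[C@@H]2[C@@H](O)C[C@@]1(C)O | intermediate
28 | (13R)-13,14-epoxy-15-norlabdane-6α,8α-diol | C3O[C@]3(C)CC[C@@H]1[C@@]2(C)CCCC(C)(C)[C@@H]2[C@@H](O)C[C@@]1(C)O | intermediate
29 | (13R)-labd-14-ene-6α,8α,13-triol | C=C[C@](C)(O)CC[C@@H]1[C@@]2(C)CCCC(C)(C)[C@@H]2[C@@H](O)C[C@@]1(C)O | intermediate
30 | angelic acid, (Z)-2-methylbut-2-enoic acid | C/C=C(/C)C(=O)O | starting material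
31 | angelic 2,4,6-trichlorobenzoic anhydride | C/C=C(/C)C(=O)OC(=O)c1c(Cl)cc(Cl)cc1Cl | intermediate
32 | (13R)-6α-angeloyloxylabd-14-ene-8α,13-diol | C=C[C@](C)(O)CC[C@@H]1[C@@]2(C)CCCC(C)(C)[C@@H]2[C@@H](OC(=O)/C(C)=C\C)C[C@@]1(C)O | target

**Total step count:** 20 (19 in the main line, 1 for iodide 20).
**Longest linear sequence:** 19 steps (1 → 32: steps 1–11 and 13–20).

**Steps most likely to fail**

**Step 9.** The oxidant may attack the more electron-rich enol-ether bond C8=C9 instead of C6=C7, or the α-facial preference at C6 may erode. The fallback sets out from 13 and replaces epoxidation by a cycloaddition. Sensitised photo-oxygenation (O2, tetraphenylporphyrin, hν, CH2Cl2, −78 °C) lets singlet oxygen add [4+2] across C6 and C9 of the ring diene. Both C–O bonds must form on one face, and the C9 terminus lies next to the β-methyl C20, so addition is confined to the α face and to the γ-carbon, giving the 6α,9α-epidioxy silyl ketal F1. Thiourea in MeOH cleaves the O–O bond, and the C9 silyl hemiketal collapses to the enone, which returns the route to 15.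

**Step 17.** Opening of the ring epoxide may be sluggish or misdirected, because attack at C7 is not trans-diaxial and occurs next to the C6 alkoxide, and forcing conditions may induce rearrangement. The fallback sets out from 24 and drops steps 16 and 17. LiAlH4 at 0 °C opens only the chain epoxide to (13R)-15-norlabd-7-ene-6α,13,14-triol F2. A Mukaiyama hydration (Mn(dpm)3 cat., PhSiH3, O2, iPrOH, then P(OEt)3) then places hydrogen on C7 and traps the tertiary C8 radical with O2 on the α face, away from the syn-axial C20. This returns the route to 26.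

**Step 4.** Hydrogen atom transfer to, or oligomerisation of, the unhindered vinyl ketone may outrun activation of the isopropenyl group. The fallback sets out from 4, keeps the C3–C4 closure, and moves the activating group out of the ring.
- Enolate 6 is alkylated with methyl 2-(bromomethyl)acrylate, again anti to the isopropenyl group, to give 6-[2-(methoxycarbonyl)allyl]-6-methylcarvone F3.
- Fe(acac)3/PhSiH3/EtOH generates the same C4 radical, which closes 6-endo onto the terminal CH2 of this more robust methacrylate-type acceptor to give methyl 9-oxo-11-nordrim-7-ene-2-carboxylate F4.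
- LiOH hydrolysis gives 9-oxo-11-nordrim-7-ene-2-carboxylic acid F5.
- N-hydroxypyridine-2-thione/DCC gives the Barton ester F6.
- Reductive decarboxylation (t-BuSH, hν) returns the route to 12. Steps 2–7 are bypassed and C1 is never oxygenated.

**Further compounds**
F1 | step 9 | 6α,9α-epidioxy-9β-(tert-butyldimethylsilyloxy)-11-nordrim-7-ene | CC1=C[C@@H]2OO[C@@]1(O[Si](C)(C)C(C)(C)C)[C@@]3(C)CCCC(C)(C)[C@H]23
F2 | step 17 | (13R)-15-norlabd-7-ene-6α,13,14-triol | OC[C@](C)(O)CC[C@@H]1[C@@]2(C)CCCC(C)(C)[C@@H]2[C@@H](O)C=C1C
F3 | step 4 | 6-[2-(methoxycarbonyl)allyl]-6-methylcarvone, allyl arm trans to isopropenyl | O=C1[C@@](C)(CC(=C)C(=O)OC)[C@H](C(C)=C)CC=C1C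
F4 | step 4 | methyl 9-oxo-11-nordrim-7-ene-2-carboxylate, C2 epimers | O=C1[C@@]2(C)CC(C(=O)OC)CC(C)(C)[C@@H]2CC=C1C
F5 | step 4 | 9-oxo-11-nordrim-7-ene-2-carboxylic acid, C2 epimers | O=C1[C@@]2(C)CC(C(=O)O)CC(C)(C)[C@@H]2CC=C1C
F6 | step 4 | 2-thioxopyridin-1(2H)-yl 9-oxo-11-nordrim-7-ene-2-carboxylate | O=C1[C@@]2(C)CC(C(=O)ON3C=CC=CC3=S)CC(C)(C)[C@@H]2CC=C1C
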